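**Retrosynthetic overview**
- The route rests on one feature: the isopropenyl carbon C4 on C5 and the acid chain C1–C2–C3 on quaternary C10 lie cis on ring B (C5–C10), so they are read as the two ends of an opened, cis-fused ring A (C10, C1, C2, C3, C4, C5) with a gem-dimethyl ketone.
- Target ⇐ 12-hydroxy-11,14-quinone ⇐ trimethyl ether seco acid 18 ⇐ seven-membered lactone 17 ⇐ Baeyer–Villiger oxidation of the cis-fused 3,7-diketone 16 (ring A cleaved between C3 and C4).
- Ring A ⇐ tethered conjugate addition: the C4 enolate of the isopropyl ketone chain on C10 adds to C5 of the ring B enone (C5=C6–C7=O) of naphthalenone 14.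
- Ring B ⇐ Friedel–Crafts acylation (C7–C8) of the Z-enoic acid 12 ⇐ Z-olefination of aldehyde 10; C10 ⇐ enamine-catalysed Michael addition of 2-arylpropanal 8 to 4-methylpent-1-en-3-one 9.
- Ring C ⇐ two directed lithiations of 1,2,4-trimethoxybenzene. Order of ring formation: C (bought), B (step 9), A (step 10, opened again in steps 11 and 12).

Key step: step 10

Remark 1: carbon numbers C1–C20 are those of the abietane skeleton of 16 (ring A: C10, C1, C2, C3, C4, C5; ring B: C5, C6, C7, C8, C9, C10; ring C: C8, C9, C11, C12, C13, C14) and are used for every compound from 10 onwards.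
Remark 2 (assumption): the sense of induction in step 6 is assigned from the hydrogen-bond-directed enamine model of proline-derived catalysts; if the opposite sense were found, the mirror-image catalyst would be used.

**Step 1**
Reactants: 1 1,2,4-trimethoxybenzene
Product: 3 2-(2,3,6-trimethoxyphenyl)propan-2-ol, via aryllithium 2 (not isolated)
Conditions: n-BuLi, THF, 0 °C to rt; acetone, −78 °C to rt; H2O
Reagents that add atoms: acetone, CC(C)=O
Why: Directed ortho-metalation removes the proton at C3, which is flanked by two methoxy groups and is the most acidic, and the aryllithium adds to the carbonyl group of acetone.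

**Step 2**
Reactants: 3 2-(2,3,6-trimethoxyphenyl)propan-2-ol
Product: 4 1,2,4-trimethoxy-3-(propan-2-yl)benzene
Conditions: Et3SiH, CF3CO2H, CH2Cl2, 0 °C to rt
Reagents that add atoms: none
Why: Ionic hydrogenation: the acid ionises the tertiary benzylic alcohol and the silane delivers hydride to the cation.

**Step 3**
Reactants: 4 1,2,4-trimethoxy-3-(propan-2-yl)benzene
Product: 6 1-[2,3,5-trimethoxy-4-(propan-2-yl)phenyl]ethan-1-one, via aryllithium 5 (not isolated)
Conditions: n-BuLi, TMEDA, THF, 0 °C; MeC(O)N(OMe)Me, −78 °C to rt; H2O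
Reagents that add atoms: N-methoxy-N-methylacetamide, CC(=O)N(C)OC
Why: Directed ortho-metalation followed by Weinreb ketone synthesis; of the two ring protons left, H6 should be removed, because it is ortho to the unhindered methoxy group at C1, meta to two further methoxy groups and para only to the alkyl group, whereas H5 is para to a methoxy group and its neighbouring methoxy group is held by the isopropyl group with its methyl turned towards H5, so that the acetyl group enters at the later C9.

**Step 4**
Reactants: 6 1-[2,3,5-trimethoxy-4-(propan-2-yl)phenyl]ethan-1-one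
Product: 7 1-methoxy-2-[2,3,5-trimethoxy-4-(propan-2-yl)phenyl]prop-1-ene (E/Z mixture)
Conditions: Ph3P(CH2OMe)Cl, KOt-Bu, THF, 0 °C to rt
Reagents that add atoms: (methoxymethyl)triphenylphosphonium chloride, COC[P+](c1ccccc1)(c1ccccc1)c1ccccc1.[Cl-]
Why: Wittig methoxymethylenation of the aryl methyl ketone adds the one carbon that becomes C5; the alkene geometry is of no consequence.

**Step 5**
Reactants: 7 1-methoxy-2-[2,3,5-trimethoxy-4-(propan-2-yl)phenyl]prop-1-ene
Product: 8 2-[2,3,5-trimethoxy-4-(propan-2-yl)phenyl]propanal (racemic)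
Conditions: 2 M HCl, THF, rt
Reagents that add atoms: water, O
Why: Acid hydrolysis of the enol ether (protonation at carbon, hydration, loss of methanol) gives the aldehyde from both isomers; its stereocentre is racemic and is erased in the next step.

**Step 6**
Reactants: 8 2-[2,3,5-trimethoxy-4-(propan-2-yl)phenyl]propanal; 9 4-methylpent-1-en-3-one
Product: 10 (2S)-2,6-dimethyl-5-oxo-2-[2,3,5-trimethoxy-4-(propan-2-yl)phenyl]heptanal
Conditions: (R)-N-(4-dodecylphenylsulfonyl)pyrrolidine-2-carboxamide (20 mol %), 4 Å molecular sieves, ClCH2CH2Cl, rt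
Reagents that add atoms: none
Why: Enamine-catalysed asymmetric Michael addition of an α-branched aldehyde to a vinyl ketone: the pyrrolidine forms the E-enamine (aryl anti to nitrogen), and the acidic sulfonamide N–H steers the enone to the Si face of the enamine carbon, which should set quaternary C10 as (S) and install the complete C1–C4 chain.

**Step 7**
Reactants: 10 (2S)-2,6-dimethyl-5-oxo-2-[2,3,5-trimethoxy-4-(propan-2-yl)phenyl]heptanal
Product: 11 methyl (2Z,4R)-4,8-dimethyl-7-oxo-4-[2,3,5-trimethoxy-4-(propan-2-yl)phenyl]non-2-enoate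
Conditions: (CF3CH2O)2P(O)CH2CO2Me, KN(SiMe3)2, 18-crown-6, THF, −78 °C
Reagents that add atoms: methyl 2-[bis(2,2,2-trifluoroethoxy)phosphoryl]acetate, COC(=O)CP(=O)(OCC(F)(F)F)OCC(F)(F)F
Why: Still–Gennari variant of the Horner–Wadsworth–Emmons olefination: the preformed, weakly basic phosphonate anion attacks the aldehyde in preference to the ketone, and fast elimination from the first-formed adduct should give the Z-enoate (C5=C6, C7).

**Step 8**
Reactants: 11 methyl (2Z,4R)-4,8-dimethyl-7-oxo-4-[2,3,5-trimethoxy-4-(propan-2-yl)phenyl]non-2-enoate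
Product: 12 (2Z,4R)-4,8-dimethyl-7-oxo-4-[2,3,5-trimethoxy-4-(propan-2-yl)phenyl]non-2-enoic acid
Conditions: LiOH, THF–H2O, 0 °C to rt; then 1 M HCl
Reagents that add atoms: lithium hydroxide, [Li+].[OH-]
Why: Saponification of the unhindered methyl ester under conditions too mild to enolise the isopropyl ketone or to isomerise the Z-alkene.

**Step 9**
Reactants: 12 (2Z,4R)-4,8-dimethyl-7-oxo-4-[2,3,5-trimethoxy-4-(propan-2-yl)phenyl]non-2-enoic acid
Product: 14 (4R)-5,6,8-trimethoxy-4-methyl-4-(4-methyl-3-oxopentyl)-7-(propan-2-yl)naphthalen-1(4H)-one, via mixed anhydride 13 (not isolated)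
Conditions: (CF3CO)2O, CH2Cl2, 0 °C to rt
Reagents that add atoms: none
Why: Intramolecular Friedel–Crafts acylation: the Z geometry holds the activated carboxyl next to C8, the only free ring position (ortho and para to methoxy groups), so ring B closes directly at the enone oxidation level and no dehydrogenation beside the side-chain ketone is needed.

**Step 10**
Reactants: 14 (4R)-5,6,8-trimethoxy-4-methyl-4-(4-methyl-3-oxopentyl)-7-(propan-2-yl)naphthalen-1(4H)-one
Product: 16 (4bR,8aR)-1,3,4-trimethoxy-4b,8,8-trimethyl-2-(propan-2-yl)-4b,5,6,8,8a,9-hexahydrophenanthrene-7,10-dione (cis-fused; 5R,10R in abietane numbering), via potassium enolate 15 (not isolated)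
Conditions: KOt-Bu (0.3 equiv), t-BuOH–THF, 0 °C to rt
Reagents that add atoms: none
Why: KOt-Bu in t-BuOH enolises the isopropyl ketone reversibly, and the tetrasubstituted C4 enolate 15 adds to C5, the β-carbon of the ring B enone (C5=C6–C7=O), which forms the C4–C5 bond and ring A (C10, C1, C2, C3, C4, C5); protonation of the resulting C6–C7 enolate by t-BuOH gives 16 and returns the base. The closest known reaction type is the intramolecular Michael addition of a ketone enolate to a cyclohexenone that gives a cis-fused decalin. Ring A closes in the 6-exo-trig mode, the C5=C6 bond lying outside the new ring. The new stereocentre C5 is controlled by C10 alone: the three-atom tether C1–C2–C3 holds the enolate carbon over the face of the nearly flat ring B that carries the chain, so C4 bonds to C5 cis to C1 and the ring fusion must be cis. The step needs regioselection between two enolates and chemoselection between two carbonyl groups: the C2 enolate could close only a four-membered ring and is returned by proton exchange, and the ring B enone has no enolisable hydrogen (C10 is quaternary, C5 and C6 are vinylic), so it can act only as the acceptor.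

**Step 11**
Reactants: 16 (4bR,8aR)-1,3,4-trimethoxy-4b,8,8-trimethyl-2-(propan-2-yl)-4b,5,6,8,8a,9-hexahydrophenanthrene-7,10-dione
Product: 17 (5R,10R)-11,12,14-trimethoxy-7-oxo-3,4-seco-abieta-8,11,13-trien-3,4-olide (seven-membered lactone, ring oxygen between C3 and C4)
Conditions: mCPBA, NaHCO3, CH2Cl2, rt
Reagents that add atoms: 3-chloroperoxybenzoic acid, O=C(OO)c1cccc(Cl)c1
Why: Baeyer–Villiger oxidation: the peracid adds to the aliphatic C3 ketone in preference to the conjugated, electron-rich aryl ketone C7, and the tertiary carbon C4 migrates to oxygen with retention, leaving C5 and C10 untouched.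

**Step 12**
Reactants: 17 (5R,10R)-11,12,14-trimethoxy-7-oxo-3,4-seco-abieta-8,11,13-trien-3,4-olide
Product: 18 3-[(1R,2S)-5,7,8-trimethoxy-1-methyl-4-oxo-6-(propan-2-yl)-2-(prop-1-en-2-yl)-1,2,3,4-tetrahydronaphthalen-1-yl]propanoic acid
Conditions: TsOH·H2O (0.2 equiv), toluene, 80 °C
Reagents that add atoms: none
Why: Acid-catalysed alkyl–oxygen cleavage of the tertiary lactone (E1 elimination): the C4 cation loses a methyl proton to give the isopropenyl group and the free acid, the tetrasubstituted C4=C5 alkene being disfavoured by allylic strain against the C10 substituents.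

**Step 13**
Reactants: 18 3-[(1R,2S)-5,7,8-trimethoxy-1-methyl-4-oxo-6-(propan-2-yl)-2-(prop-1-en-2-yl)-1,2,3,4-tetrahydronaphthalen-1-yl]propanoic acid
Product: 19 3-[(1R,2S)-7-methoxy-1-methyl-4,5,8-trioxo-6-(propan-2-yl)-2-(prop-1-en-2-yl)-1,2,3,4,5,8-hexahydronaphthalen-1-yl]propanoic acid
Conditions: (NH4)2Ce(NO3)6, MeCN–H2O, 0 °C
Reagents that add atoms: water, O
Why: Oxidative demethylation of the para-related methoxy groups at C11 and C14 gives the para-quinone (water attacks the ring carbons and methanol leaves), and the C12 methoxy group is kept as a vinylogous ester.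

**Step 14**
Reactants: 19 3-[(1R,2S)-7-methoxy-1-methyl-4,5,8-trioxo-6-(propan-2-yl)-2-(prop-1-en-2-yl)-1,2,3,4,5,8-hexahydronaphthalen-1-yl]propanoic acid
Product: 20 3-[(1R,2S)-7-hydroxy-1-methyl-4,5,8-trioxo-6-(propan-2-yl)-2-(prop-1-en-2-yl)-1,2,3,4,5,8-hexahydronaphthalen-1-yl]propanoic acid
Conditions: LiOH (3.2 equiv), THF–H2O, 0 °C, argon; then 1 M HCl
Reagents that add atoms: lithium hydroxide, [Li+].[OH-]
Why: Addition–elimination of hydroxide at C12 (hydrolysis of the vinylogous methyl ester of the quinone), run cold, briefly and with measured base so that enolisation at C6 cannot go on to remove the C5 hydrogen.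

**Step 15**
Reactants: 20 3-[(1R,2S)-7-hydroxy-1-methyl-4,5,8-trioxo-6-(propan-2-yl)-2-(prop-1-en-2-yl)-1,2,3,4,5,8-hexahydronaphthalen-1-yl]propanoic acid
Product: 21 3-[(1R,2S)-5,7,8-trihydroxy-1-methyl-4-oxo-6-(propan-2-yl)-2-(prop-1-en-2-yl)-1,2,3,4-tetrahydronaphthalen-1-yl]propanoic acid (CNP0198818.2)
Conditions: Na2S2O4, EtOAc–H2O (degassed), rt, argon
Reagents that add atoms: none
Why: Dithionite reduction of the quinone to the hydroquinone leaves the ketone, the alkene and the acid untouched; the triol should be handled under argon.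

**Compound list**
1 | 1,2,4-trimethoxybenzene | COc1ccc(OC)c(OC)c1 | starting material
2 | (2,3,6-trimethoxyphenyl)lithium | COc1ccc(OC)c([Li])c1OC | intermediate
3 | 2-(2,3,6-trimethoxyphenyl)propan-2-ol | COc1ccc(OC)c(C(C)(C)O)c1OC | intermediate
4 | 1,2,4-trimethoxy-3-(propan-2-yl)benzene | COc1ccc(OC)c(C(C)C)c1OC | intermediate
5 | [2,3,5-trimethoxy-4-(propan-2-yl)phenyl]lithium | [Li]c1cc(OC)c(C(C)C)c(OC)c1OC | intermediate
6 | 1-[2,3,5-trimethoxy-4-(propan-2-yl)phenyl]ethan-1-one | CC(=O)c1cc(OC)c(C(C)C)c(OC)c1OC | intermediate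
7 | 1-methoxy-2-[2,3,5-trimethoxy-4-(propan-2-yl)phenyl]prop-1-ene (E/Z mixture) | COC=C(C)c1cc(OC)c(C(C)C)c(OC)c1OC | intermediate
8 | 2-[2,3,5-trimethoxy-4-(propan-2-yl)phenyl]propanal (racemic) | CC(C=O)c1cc(OC)c(C(C)C)c(OC)c1OC | intermediate
9 | 4-methylpent-1-en-3-one | C=CC(=O)C(C)C | starting material
10 | (2S)-2,6-dimethyl-5-oxo-2-[2,3,5-trimethoxy-4-(propan-2-yl)phenyl]heptanal | O=C[C@@](C)(CCC(=O)C(C)C)c1cc(OC)c(C(C)C)c(OC)c1OC | intermediate
11 | methyl (2Z,4R)-4,8-dimethyl-7-oxo-4-[2,3,5-trimethoxy-4-(propan-2-yl)phenyl]non-2-enoate | COC(=O)/C=C\[C@@](C)(CCC(=O)C(C)C)c1cc(OC)c(C(C)C)c(OC)c1OC | intermediate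
12 | (2Z,4R)-4,8-dimethyl-7-oxo-4-[2,3,5-trimethoxy-4-(propan-2-yl)phenyl]non-2-enoic acid | OC(=O)/C=C\[C@@](C)(CCC(=O)C(C)C)c1cc(OC)c(C(C)C)c(OC)c1OC | intermediate
13 | (2Z,4R)-4,8-dimethyl-7-oxo-4-[2,3,5-trimethoxy-4-(propan-2-yl)phenyl]non-2-enoic trifluoroacetic anhydride | O=C(OC(=O)C(F)(F)F)/C=C\[C@@](C)(CCC(=O)C(C)C)c1cc(OC)c(C(C)C)c(OC)c1OC | intermediate
14 | (4R)-5,6,8-trimethoxy-4-methyl-4-(4-methyl-3-oxopentyl)-7-(propan-2-yl)naphthalen-1(4H)-one | CC(C)C(=O)CC[C@]1(C)C=CC(=O)c2c(OC)c(C(C)C)c(OC)c(OC)c12 | intermediate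
15 | potassium enolate of 14 (C3–O−, C3=C4 tetrasubstituted) | [K+].CC(C)=C([O-])CC[C@]1(C)C=CC(=O)c2c(OC)c(C(C)C)c(OC)c(OC)c12 | intermediate
16 | (4bR,8aR)-1,3,4-trimethoxy-4b,8,8-trimethyl-2-(propan-2-yl)-4b,5,6,8,8a,9-hexahydrophenanthrene-7,10-dione | CC1(C)C(=O)CC[C@@]2(C)c3c(OC)c(OC)c(C(C)C)c(OC)c3C(=O)C[C@@H]12 | intermediate
17 | (5R,10R)-11,12,14-trimethoxy-7-oxo-3,4-seco-abieta-8,11,13-trien-3,4-olide | CC1(C)OC(=O)CC[C@@]2(C)c3c(OC)c(OC)c(C(C)C)c(OC)c3C(=O)C[C@@H]12 | intermediate
18 | 3-[(1R,2S)-5,7,8-trimethoxy-1-methyl-4-oxo-6-(propan-2-yl)-2-(prop-1-en-2-yl)-1,2,3,4-tetrahydronaphthalen-1-yl]propanoic acid | C=C(C)[C@@H]1CC(=O)c2c(OC)c(C(C)C)c(OC)c(OC)c2[C@]1(C)CCC(=O)O | intermediate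
19 | 3-[(1R,2S)-7-methoxy-1-methyl-4,5,8-trioxo-6-(propan-2-yl)-2-(prop-1-en-2-yl)-1,2,3,4,5,8-hexahydronaphthalen-1-yl]propanoic acid | C=C(C)[C@@H]1CC(=O)C2=C(C(=O)C(OC)=C(C(C)C)C2=O)[C@]1(C)CCC(=O)O | intermediate
20 | 3-[(1R,2S)-7-hydroxy-1-methyl-4,5,8-trioxo-6-(propan-2-yl)-2-(prop-1-en-2-yl)-1,2,3,4,5,8-hexahydronaphthalen-1-yl]propanoic acid | C=C(C)[C@@H]1CC(=O)C2=C(C(=O)C(O)=C(C(C)C)C2=O)[C@]1(C)CCC(=O)O | intermediate
21 | 3-[(1R,2S)-5,7,8-trihydroxy-1-methyl-4-oxo-6-(propan-2-yl)-2-(prop-1-en-2-yl)-1,2,3,4-tetrahydronaphthalen-1-yl]propanoic acid | C=C(C)[C@@H]1CC(=O)c2c(O)c(C(C)C)c(O)c(O)c2[C@]1(C)CCC(=O)O | target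

Total step count: 15
Longest linear sequence: 15 steps (from 1 to 21)

**Steps most likely to fail**

Step 10. The conjugate addition may stall because the tetrasubstituted enolate carbon must bond to C5 next to quaternary C10; under reversible base the retro-Michael reaction, aldol closure of the C2 enolate onto the C7 carbonyl or oxygen attack of the enolate at C5 may then take over. The fallback sets out from 14 and comes back at 16. The ketone is silylated under equilibrating conditions (Me3SiCl, Et3N, DMF, 80 °C) to the tetrasubstituted trimethylsilyl enol ether F1. This is then closed by a Mukaiyama–Michael addition (TiCl4, CH2Cl2, −78 °C; H2O), in which the Lewis acid activates the enone and the addition is not reversible. Any less substituted enol ether present cannot cyclise and returns 14 on work-up.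

Step 6. Facial discrimination may be poor, because the ortho-methoxy group twists the aryl ring out of the enamine plane and weakens control of the enamine geometry, and condensation of the catalyst with the hindered aldehyde may be slow. The fallback sets out from 8 and 9 and comes back at 10. The addition is run as a base-catalysed Michael reaction without a chiral catalyst (DBU, THF, rt) to give the racemic keto aldehyde F2. It is resolved by preparative supercritical-fluid chromatography on a chiral stationary phase; the (S)-enantiomer is 10, and the (R)-enantiomer F3 is set aside.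

Step 11. Oxygen insertion may occur at the wrong carbonyl group (migration of the electron-rich aryl carbon C8 at the C7 ketone), or addition of the peracid to the hindered C3 carbonyl may be slow enough for oxidation of ring C to compete. The fallback sets out from 16, replaces steps 11 and 12 and comes back at 18. The C3 ketone is converted into the (E)-oxime F4 (NH2OH·HCl, NaOAc, EtOH, 60 °C). Beckmann fragmentation (TsCl, pyridine, 80 °C) then cleaves the C3–C4 bond; the C4 cation loses a methyl proton, which gives the isopropenyl nitrile F5. Hydrolysis of the nitrile (KOH, EtOH–H2O, reflux; then HCl) gives the acid 18.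

**Further compounds**
F1 | step 10 | (4R)-5,6,8-trimethoxy-4-methyl-4-[4-methyl-3-(trimethylsilyloxy)pent-3-en-1-yl]-7-(propan-2-yl)naphthalen-1(4H)-one | CC(C)=C(CC[C@]1(C)C=CC(=O)c2c(OC)c(C(C)C)c(OC)c(OC)c12)O[Si](C)(C)C
F2 | step 6 | 2,6-dimethyl-5-oxo-2-[2,3,5-trimethoxy-4-(propan-2-yl)phenyl]heptanal (racemic) | O=CC(C)(CCC(=O)C(C)C)c1cc(OC)c(C(C)C)c(OC)c1OC
F3 | step 6 | (2R)-2,6-dimethyl-5-oxo-2-[2,3,5-trimethoxy-4-(propan-2-yl)phenyl]heptanal | O=C[C@](C)(CCC(=O)C(C)C)c1cc(OC)c(C(C)C)c(OC)c1OC
F4 | step 11 | (4bR,8aR,7E)-7-(hydroxyimino)-1,3,4-trimethoxy-4b,8,8-trimethyl-2-(propan-2-yl)-4b,5,6,7,8,8a-hexahydrophenanthren-10(9H)-one | CC1(C)/C(=N/O)CC[C@@]2(C)c3c(OC)c(OC)c(C(C)C)c(OC)c3C(=O)C[C@@H]12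
F5 | step 11 | 3-[(1R,2S)-5,7,8-trimethoxy-1-methyl-4-oxo-6-(propan-2-yl)-2-(prop-1-en-2-yl)-1,2,3,4-tetrahydronaphthalen-1-yl]propanenitrile | C=C(C)[C@@H]1CC(=O)c2c(OC)c(C(C)C)c(OC)c(OC)c2[C@]1(C)CCC#N
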